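All constants are those of an exercise.

Counted per litre of the first phase, this is the flask I reckoned.

    reagent in the reaction phase + target → over-reacted product (k1 = 39.7 L mol⁻¹ s⁻¹)
    reagent in the reaction phase ⇌ reagent in the second phase, rate k2*([reagent in the reaction phase] - [reagent in the second phase]/K2) per volume of the first phase (K2 = 0.35, k2 = 0.143 s⁻¹)
    crystals ⇌ target, rate k3*(cs3 - [target]) while solid is left; crystals form when [target] > cs3 (cs3 = 0.58 mM, k3 = 14.3 s⁻¹)
    substrate ⇌ dormant form (K4 = 6.41, k4 = 0.0750 s⁻¹)
    substrate + reagent in the reaction phase → target (k5 = 93.5 L mol⁻¹ s⁻¹)
    target → over-reaction product (k6 = 2.99 × 10⁻⁴ s⁻¹)

substrate 0.010 M; reagent in the second phase 0.0120 M; time 8.0 s; volume of the second phase over the first 1.0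

1. amount of target and crystals together at 8.0 s, in percent of the substrate charged
2. concentration of target in solution at 8.0 s, in percent of saturation

- for target the crystals are counted in
- in the second phase: reagent in the second phase; everything else is in the first
- charges count per volume of the first phase; a concentration in a rate is the amount of a species over the volume of its own phase; every rate counts per litre of the first phase
- as a solid, counted per litre of solution: crystals
- run time (flask): 8.0 s

I began with the feed. I dropped the back-flow of reagent, and the transfer integrated in closed form. The second phase then empties at the feed constant k_f, the transfer coefficient over the partition ratio and the volume ratio, 0.409 s⁻¹. Reagent delivered by time t is its charge times 1 − exp(−k_f t), which by 8.0 s came to 11.5 mM.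

My first way followed the substrate. I let it fall as fast as the feed falls, which holds [reagent in the reaction phase] steady at b, where the substrate step's constant times b plus the dormancy constant equals k_f, so b was 3.57 mM. Dropping the back-flow was rough late on: by 8.0 s the closed form put [reagent in the second phase] over the partition ratio at 1.30 mM, less than b, so my delivered 11.5 mM was a high figure. The dormant form then took 18.4% of the substrate consumed, and 78.5% of the charge had reacted onward. Saturation, 0.58 mM, lies below the charge, so I held dissolved target there once crystals stood. I then gave over-reaction a constant rate, which took 6.57%. That left 72.0% as target and crystals.

My second way counted reagent. Each target costs one reagent and each over-reacted product two, so delivered reagent less the standing b less two shares of over-reaction gave 66.6%.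

The two parted by 5.4 percentage points, and the first way cheated. The reaction phase starts empty, and filling it to b at the opening feed takes 0.728 s, while substrate goes dormant from the start. That costs 5.46%, which brought the first way to 66.5%. I committed to 66.6%, with the dropped back-flow as its weak point.

The forecast gave 70%, range 65% to 75%, and 101%, range 100% to 102%, reasoning that “about a fifth of it is parked in the dormant form”. Its yield stood above mine.

The simulation gave 66.0% and 102%, both within the forecast's ranges, with the dormant form at 21.2%. The neighbour flask, charged with 0.040 M of substrate, has reagent as its limiting reagent. Its k_f is the same 0.409 s⁻¹, so I carried over the same 11.5 mM delivered by 8.00 s, which is 28.7% of its substrate. In that flask reagent in the reaction phase stood at 1.79 × 10⁻⁴ M, and the answer to "y" was 27.5%, with 37.9% of its substrate still free.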